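**Retrosynthetic overview**

1. The target is reached by phenol desilylation and oxidation of a C9′ carbinol. The base-sensitive β,γ-unsaturated α-methyl ketone is carried as a silyl-protected alcohol, and C8′ comes from an anti-crotylation of 4-methylpent-3-en-1-ol.
2. C5′–C6′ is cut to a chroman allylic bromide 9 and a C10 Grignard reagent 17 (copper-catalysed coupling). Bromide 9 comes from SeO2 oxidation of the (E)-methyl group at the prenyl end of chroman 7.
3. Chroman 7 is cut at C4–C4a and O1–C8a to aryl iodide 2 (from 4-iodo-3-methylphenol) and γ-bromo tertiary alcohol 6 (two steps from (R)-linalool, which supplies C2 with its configuration, C3, C4 and six side-chain carbons). The two are joined in one palladium/norbornene relay: ortho C–H alkylation, then ipso C–O coupling.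
4. Enabling feature: in the benzene ring the ether carbon C8a lies between C8, which carries a methyl group, and C4a, which carries the ring CH2. This is an ipso carbon with one blocked and one alkylated ortho position, exactly what a Catellani relay builds on a 2-methylaryl iodide.
5. Ring order: the benzene ring is bought; the dihydropyran ring is the only ring formed (step 4).

Key step: step 4

Assumption: atom numbers follow the chroman ring (O1, C2, C3, C4, C4a, C5 to C8, C8a) and primed numbers the side chain (C1′ on C2 to C13′); commercial (R)-(−)-linalool and the crotylation catalyst are taken to give material of high enantiomeric purity, because C2 and C8′ are set independently and a minor enantiomer of either fragment would end up as a diastereomer of the target.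

**Route**

Step 1
Reactants: 1 4-iodo-3-methylphenol
Product: 2 (4-iodo-3-methylphenoxy)tri(propan-2-yl)silane
Conditions: TIPSCl (1.2 equiv), imidazole (2 equiv), DMF, rt
Reagents that add atoms: chlorotri(propan-2-yl)silane (TIPSCl), CC(C)[Si](Cl)(C(C)C)C(C)C
Why: Standard phenol silylation; the bulky triisopropylsilyl ether should tolerate carbonate base in non-polar solvent, organomagnesium reagents and mild acid, and is removable at the end with buffered fluoride.

Step 2
Reactants: 3 (R)-(−)-linalool, (3R)-3,7-dimethylocta-1,6-dien-3-ol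
Product: 5 (3R)-3,7-dimethyloct-6-ene-1,3-diol, via B-alkyl-9-BBN adduct 4 (not isolated)
Conditions: 9-BBN (1.5 equiv), THF, 0 °C → rt; then 3 M NaOH, 30 % H2O2, 0 °C → rt
Reagents that add atoms: 9-borabicyclo[3.3.1]nonane (9-BBN), B1C2CCCC1CCC2 (boron enters 4 only); hydrogen peroxide, OO (the new oxygen of 5)
Why: Anti-Markovnikov hydroboration–oxidation; 9-BBN should react with the monosubstituted vinyl group far faster than with the trisubstituted alkene, and the tertiary carbinol centre is not touched.

Step 3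
Reactants: 5 (3R)-3,7-dimethyloct-6-ene-1,3-diol
Product: 6 (3R)-1-bromo-3,7-dimethyloct-6-en-3-ol
Conditions: CBr4 (1.2 equiv), PPh3 (1.25 equiv), CH2Cl2, 0 °C
Reagents that add atoms: tetrabromomethane, BrC(Br)(Br)Br
Why: Appel bromination should convert only the primary alcohol, because the hindered tertiary alcohol does not give a displaceable alkoxyphosphonium ion under these mild conditions, and no bond to the stereocentre is involved.

Step 4
Reactants: 2 (4-iodo-3-methylphenoxy)tri(propan-2-yl)silane; 6 (3R)-1-bromo-3,7-dimethyloct-6-en-3-ol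
Product: 7 {[(2R)-2,8-dimethyl-2-(4-methylpent-3-en-1-yl)-3,4-dihydro-2H-chromen-6-yl]oxy}tri(propan-2-yl)silane
Conditions: Pd(OAc)2 (10 mol %), XPhos (20 mol %), norbornene (1 equiv), Cs2CO3 (3 equiv), 6 (1.5 equiv), 1,4-dioxane, 100 °C
Reagents that add atoms: none
Why: Proposed new method: zerovalent palladium inserts into the C–I bond of 2 (the future C8a), norbornene carbopalladation and C–H palladation at the only free ortho position (the future C4a) give an aryl–norbornyl palladacycle, the primary C–Br bond of 6 adds oxidatively to give tetravalent palladium, aryl–alkyl reductive elimination forms C4–C4a, the now doubly ortho-substituted aryl expels norbornene by β-carbon elimination, and the divalent arylpalladium, bound to the tethered tertiary alkoxide, forms O1–C8a by C–O reductive elimination. The closest known reaction types are the palladium/norbornene annulation of aryl iodides with epoxides to 2,3-dihydrobenzofurans (ortho alkylation, then ipso C–O termination), the Catellani ortho alkylation with primary alkyl bromides, and the palladium-catalysed cyclisation of aryl halides carrying tertiary alcohols to 2,2-disubstituted chromans; what is new is their merger with a γ-bromo tertiary alcohol. The dihydropyran ring, the only ring closed, is formed by reductive elimination from a seven-membered aryl–palladium–alkoxide chelate and not by an ionic displacement, so the tertiary C–O bond is never at risk. No stereocentre is created: C2 is the carbinol carbon of (R)-linalool and none of its four bonds is broken. The step needs site selectivity for C4a, which the C8 methyl group secures by blocking the other ortho position and by forcing norbornene to leave after a single alkylation (ortho effect). It also needs chemoselectivity, which rests on the much faster insertion of zerovalent palladium into the aryl iodide than into the alkyl bromide, on the absence of a carbinol hydrogen (no β-hydride elimination from the palladium alkoxide) and on the reluctance of the trisubstituted alkene to undergo Heck insertion.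

Step 5
Reactants: 7 {[(2R)-2,8-dimethyl-2-(4-methylpent-3-en-1-yl)-3,4-dihydro-2H-chromen-6-yl]oxy}tri(propan-2-yl)silane
Product: 8 (2E)-5-[(2R)-2,8-dimethyl-6-{[tri(propan-2-yl)silyl]oxy}-3,4-dihydro-2H-chromen-2-yl]-2-methylpent-2-en-1-ol
Conditions: SeO2 (0.3 equiv), t-BuOOH (3 equiv), salicylic acid (0.1 equiv), CH2Cl2, rt
Reagents that add atoms: tert-butyl hydroperoxide, CC(C)(C)OO (terminal oxidant; the oxygen is passed on by the SeO2 catalyst, O=[Se]=O)
Why: Riley allylic oxidation (ene reaction, then [2,3]-sigmatropic shift) attacks the more substituted alkene carbon and, by its known preference, the (E)-methyl group, so the (E)-allylic alcohol should result, as is usual for prenyl termini.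

Step 6
Reactants: 8 (2E)-5-[(2R)-2,8-dimethyl-6-{[tri(propan-2-yl)silyl]oxy}-3,4-dihydro-2H-chromen-2-yl]-2-methylpent-2-en-1-ol
Product: 9 {[(2R)-2-[(3E)-5-bromo-4-methylpent-3-en-1-yl]-2,8-dimethyl-3,4-dihydro-2H-chromen-6-yl]oxy}tri(propan-2-yl)silane
Conditions: CBr4 (1.2 equiv), PPh3 (1.25 equiv), CH2Cl2, −20 → 0 °C
Reagents that add atoms: tetrabromomethane, BrC(Br)(Br)Br
Why: Appel bromination of a primary allylic alcohol at low temperature should proceed by direct displacement, without allylic transposition and with the E geometry kept.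

Step 7
Reactants: 10 4-methylpent-3-en-1-ol; 11 but-3-en-2-yl acetate (racemic)
Product: 12 (3S,4R)-3,7-dimethylocta-1,6-dien-4-ol
Conditions: [Ir(cod)Cl]2 (2.5 mol %), SEGPHOS (5 mol %, the enantiomer that gives the 3S,4R adduct), 4-cyano-3-nitrobenzoic acid (10 mol %), Cs2CO3 (20 mol %), 11 (2 equiv), THF, 90 °C, sealed tube
Reagents that add atoms: none
Why: Krische-type iridium-catalysed transfer-hydrogenative crotylation from the alcohol oxidation level: the conjugation-prone 4-methylpent-3-enal exists only transiently at the metal, the chiral π-crotyl iridium complex adds through a closed chair transition state that should give the anti adduct and set the methyl-bearing centre (the future C8′) under catalyst control, and the minor syn isomer is to be removed by chromatography.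

Step 8
Reactants: 12 (3S,4R)-3,7-dimethylocta-1,6-dien-4-ol
Product: 13 {[(3S,4R)-3,7-dimethylocta-1,6-dien-4-yl]oxy}triethylsilane
Conditions: TESCl (1.2 equiv), imidazole (2 equiv), CH2Cl2, 0 °C → rt
Reagents that add atoms: chlorotriethylsilane, CC[Si](Cl)(CC)CC
Why: Standard silylation; the triethylsilyl ether is chosen because mild acid should later remove it while leaving the aryl triisopropylsilyl ether in place.

Step 9
Reactants: 13 {[(3S,4R)-3,7-dimethylocta-1,6-dien-4-yl]oxy}triethylsilane
Product: 15 (3S,4R)-3,7-dimethyl-4-[(triethylsilyl)oxy]oct-6-en-1-ol, via B-alkyl-9-BBN adduct 14 (not isolated)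
Conditions: 9-BBN (1.5 equiv), THF, 0 °C → rt; then 3 M NaOH, 30 % H2O2, 0 °C
Reagents that add atoms: 9-borabicyclo[3.3.1]nonane (9-BBN), B1C2CCCC1CCC2 (boron enters 14 only); hydrogen peroxide, OO (the new oxygen of 15)
Why: Anti-Markovnikov hydroboration–oxidation, selective for the monosubstituted alkene over the trisubstituted one, with both stereocentres untouched.

Step 10
Reactants: 15 (3S,4R)-3,7-dimethyl-4-[(triethylsilyl)oxy]oct-6-en-1-ol
Product: 16 {[(3S,4R)-1-bromo-3,7-dimethyloct-6-en-4-yl]oxy}triethylsilane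
Conditions: CBr4 (1.2 equiv), PPh3 (1.25 equiv), CH2Cl2, 0 °C, solid NaHCO3 present as acid scavenger
Reagents that add atoms: tetrabromomethane, BrC(Br)(Br)Br
Why: Appel bromination of the primary alcohol under buffered conditions, which the secondary triethylsilyl ether should survive.

Step 11
Reactants: 16 {[(3S,4R)-1-bromo-3,7-dimethyloct-6-en-4-yl]oxy}triethylsilane; 9 {[(2R)-2-[(3E)-5-bromo-4-methylpent-3-en-1-yl]-2,8-dimethyl-3,4-dihydro-2H-chromen-6-yl]oxy}tri(propan-2-yl)silane
Product: 18 {[(2R)-2,8-dimethyl-2-[(3E,8S,9R)-4,8,12-trimethyl-9-[(triethylsilyl)oxy]trideca-3,11-dien-1-yl]-3,4-dihydro-2H-chromen-6-yl]oxy}tri(propan-2-yl)silane, via Grignard reagent 17 (not isolated)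
Conditions: 16 (1.3 equiv), Mg turnings, THF, 40 °C; then 9 (1.0 equiv), Li2CuCl4 (5 mol %), THF, −78 → 0 °C
Reagents that add atoms: magnesium, [Mg] (enters 17 only)
Why: Copper-catalysed cross-coupling of a primary alkyl Grignard reagent with a primary allylic bromide should substitute directly at the CH2Br carbon with the E alkene kept, as in head-to-tail joining of isoprenoid chains; no stereocentre is involved.

Step 12
Reactants: 18 {[(2R)-2,8-dimethyl-2-[(3E,8S,9R)-4,8,12-trimethyl-9-[(triethylsilyl)oxy]trideca-3,11-dien-1-yl]-3,4-dihydro-2H-chromen-6-yl]oxy}tri(propan-2-yl)silane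
Product: 19 (5R,6S,10E)-13-[(2R)-2,8-dimethyl-6-{[tri(propan-2-yl)silyl]oxy}-3,4-dihydro-2H-chromen-2-yl]-2,6,10-trimethyltrideca-2,10-dien-5-ol
Conditions: AcOH/THF/H2O (3:1:1), rt
Reagents that add atoms: none
Why: Acid hydrolysis of the secondary triethylsilyl ether should be much faster than that of the hindered aryl triisopropylsilyl ether, and the trisubstituted alkenes tolerate dilute acetic acid.

Step 13
Reactants: 19 (5R,6S,10E)-13-[(2R)-2,8-dimethyl-6-{[tri(propan-2-yl)silyl]oxy}-3,4-dihydro-2H-chromen-2-yl]-2,6,10-trimethyltrideca-2,10-dien-5-ol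
Product: 20 (6S,10E)-13-[(2R)-2,8-dimethyl-6-{[tri(propan-2-yl)silyl]oxy}-3,4-dihydro-2H-chromen-2-yl]-2,6,10-trimethyltrideca-2,10-dien-5-one
Conditions: Dess–Martin periodinane (1.5 equiv), NaHCO3 (5 equiv), CH2Cl2, 0 °C → rt
Reagents that add atoms: none
Why: Dess–Martin oxidation under buffered, non-enolising conditions should give the β,γ-unsaturated ketone without moving the alkene into conjugation and without epimerising C8′, while the phenol stays protected against oxidation.

Step 14
Reactants: 20 (6S,10E)-13-[(2R)-2,8-dimethyl-6-{[tri(propan-2-yl)silyl]oxy}-3,4-dihydro-2H-chromen-2-yl]-2,6,10-trimethyltrideca-2,10-dien-5-one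
Product: 21 (6S,10E)-13-[(2R)-6-hydroxy-2,8-dimethyl-3,4-dihydro-2H-chromen-2-yl]-2,6,10-trimethyltrideca-2,10-dien-5-one (target)
Conditions: TBAF (1.2 equiv), AcOH (1.2 equiv), THF, 0 °C
Reagents that add atoms: none
Why: Fluoride cleaves the aryl silyl ether rapidly, and the acetic acid buffer keeps the medium non-basic so that the α-stereocentre and the β,γ-alkene of the ketone should be preserved.

**Compound list**

1 | 4-iodo-3-methylphenol | Cc1cc(O)ccc1I | starting material
2 | (4-iodo-3-methylphenoxy)tri(propan-2-yl)silane | Cc1cc(O[Si](C(C)C)(C(C)C)C(C)C)ccc1I | intermediate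
3 | (R)-(−)-linalool, (3R)-3,7-dimethylocta-1,6-dien-3-ol | C=C[C@](C)(O)CCC=C(C)C | starting material
4 | (3S)-1-(9-borabicyclo[3.3.1]nonan-9-yl)-3,7-dimethyloct-6-en-3-ol (B-alkyl-9-BBN adduct; same spatial arrangement as 3, the descriptor changes by priority only) | C1CCC2CCCC1B2CC[C@](C)(O)CCC=C(C)C | intermediate
5 | (3R)-3,7-dimethyloct-6-ene-1,3-diol | OCC[C@](C)(O)CCC=C(C)C | intermediate
6 | (3R)-1-bromo-3,7-dimethyloct-6-en-3-ol | BrCC[C@](C)(O)CCC=C(C)C | intermediate
7 | {[(2R)-2,8-dimethyl-2-(4-methylpent-3-en-1-yl)-3,4-dihydro-2H-chromen-6-yl]oxy}tri(propan-2-yl)silane | CC(C)=CCC[C@]1(C)CCc2cc(O[Si](C(C)C)(C(C)C)C(C)C)cc(C)c2O1 | intermediate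
8 | (2E)-5-[(2R)-2,8-dimethyl-6-{[tri(propan-2-yl)silyl]oxy}-3,4-dihydro-2H-chromen-2-yl]-2-methylpent-2-en-1-ol | OC/C(C)=C/CC[C@]1(C)CCc2cc(O[Si](C(C)C)(C(C)C)C(C)C)cc(C)c2O1 | intermediate
9 | {[(2R)-2-[(3E)-5-bromo-4-methylpent-3-en-1-yl]-2,8-dimethyl-3,4-dihydro-2H-chromen-6-yl]oxy}tri(propan-2-yl)silane | BrC/C(C)=C/CC[C@]1(C)CCc2cc(O[Si](C(C)C)(C(C)C)C(C)C)cc(C)c2O1 | intermediate
10 | 4-methylpent-3-en-1-ol | CC(C)=CCCO | starting material
11 | but-3-en-2-yl acetate (racemic) | CC(OC(C)=O)C=C | starting material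
12 | (3S,4R)-3,7-dimethylocta-1,6-dien-4-ol | C=C[C@H](C)[C@H](O)CC=C(C)C | intermediate
13 | {[(3S,4R)-3,7-dimethylocta-1,6-dien-4-yl]oxy}triethylsilane | C=C[C@H](C)[C@H](O[Si](CC)(CC)CC)CC=C(C)C | intermediate
14 | {[(3S,4R)-1-(9-borabicyclo[3.3.1]nonan-9-yl)-3,7-dimethyloct-6-en-4-yl]oxy}triethylsilane (B-alkyl-9-BBN adduct) | C1CCC2CCCC1B2CC[C@H](C)[C@H](O[Si](CC)(CC)CC)CC=C(C)C | intermediate
15 | (3S,4R)-3,7-dimethyl-4-[(triethylsilyl)oxy]oct-6-en-1-ol | OCC[C@H](C)[C@H](O[Si](CC)(CC)CC)CC=C(C)C | intermediate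
16 | {[(3S,4R)-1-bromo-3,7-dimethyloct-6-en-4-yl]oxy}triethylsilane | BrCC[C@H](C)[C@H](O[Si](CC)(CC)CC)CC=C(C)C | intermediate
17 | {(3S,4R)-3,7-dimethyl-4-[(triethylsilyl)oxy]oct-6-en-1-yl}magnesium bromide (Grignard reagent) | Br[Mg]CC[C@H](C)[C@H](O[Si](CC)(CC)CC)CC=C(C)C | intermediate
18 | {[(2R)-2,8-dimethyl-2-[(3E,8S,9R)-4,8,12-trimethyl-9-[(triethylsilyl)oxy]trideca-3,11-dien-1-yl]-3,4-dihydro-2H-chromen-6-yl]oxy}tri(propan-2-yl)silane | CC(C)=CC[C@@H](O[Si](CC)(CC)CC)[C@@H](C)CCC/C(C)=C/CC[C@]1(C)CCc2cc(O[Si](C(C)C)(C(C)C)C(C)C)cc(C)c2O1 | intermediate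
19 | (5R,6S,10E)-13-[(2R)-2,8-dimethyl-6-{[tri(propan-2-yl)silyl]oxy}-3,4-dihydro-2H-chromen-2-yl]-2,6,10-trimethyltrideca-2,10-dien-5-ol | CC(C)=CC[C@@H](O)[C@@H](C)CCC/C(C)=C/CC[C@]1(C)CCc2cc(O[Si](C(C)C)(C(C)C)C(C)C)cc(C)c2O1 | intermediate
20 | (6S,10E)-13-[(2R)-2,8-dimethyl-6-{[tri(propan-2-yl)silyl]oxy}-3,4-dihydro-2H-chromen-2-yl]-2,6,10-trimethyltrideca-2,10-dien-5-one | CC(C)=CCC(=O)[C@@H](C)CCC/C(C)=C/CC[C@]1(C)CCc2cc(O[Si](C(C)C)(C(C)C)C(C)C)cc(C)c2O1 | intermediate
21 | (6S,10E)-13-[(2R)-6-hydroxy-2,8-dimethyl-3,4-dihydro-2H-chromen-2-yl]-2,6,10-trimethyltrideca-2,10-dien-5-one | CC(C)=CCC(=O)[C@@H](C)CCC/C(C)=C/CC[C@]1(C)CCc2cc(O)cc(C)c2O1 | target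

**Step count and risks**

Total step count: 14. Longest linear sequence: 9 steps (from 3 through steps 2, 3, 4, 5, 6, 11, 12, 13 and 14).

Steps most likely to fail:

Step 4 (proposed new method). The relay may stall after the ortho alkylation, so that the arylpalladium is protonated instead of closing the C–O bond. The bromo alcohol may also cyclise under base to an oxetane before it reaches the metal, or carbonate may cleave the aryl silyl ether. The fallback forms the same two bonds one after the other by known cross-coupling chemistry. It sets out from borane 4 (made from 3 as in step 2) and from commercial 3-bromo-5-methylphenol. The phenol is chlorinated para to the hydroxyl group (SO2Cl2, CH2Cl2, 0 °C) to give 3-bromo-4-chloro-5-methylphenol F1. This is silylated (TIPSCl, imidazole, DMF) to (3-bromo-4-chloro-5-methylphenoxy)tri(propan-2-yl)silane F2. A B-alkyl Suzuki–Miyaura coupling of 4 at the C–Br bond only (Pd(dppf)Cl2, aqueous K3PO4, THF, 60 °C) gives (3R)-1-[2-chloro-3-methyl-5-{[tri(propan-2-yl)silyl]oxy}phenyl]-3,7-dimethyloct-6-en-3-ol F3. Palladium-catalysed intramolecular etherification of the aryl chloride with the tertiary alcohol (Pd(OAc)2, 2-(di-tert-butylphosphino)-2′,4′,6′-triisopropylbiphenyl, Cs2CO3, toluene, 100 °C) closes the ring, and the route is rejoined at 7.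

Step 11. The Grignard reagent may attack the γ-carbon of the allylic bromide (allylic transposition), or may homocouple. The fallback reverses the polarity (sulfone alkylation of the Biellmann type), which cannot transpose. It sets out from 9, which with PhSO2Na in DMF at rt gives {[(2R)-2-[(3E)-5-(benzenesulfonyl)-4-methylpent-3-en-1-yl]-2,8-dimethyl-3,4-dihydro-2H-chromen-6-yl]oxy}tri(propan-2-yl)silane F6. Deprotonation (n-BuLi, THF/DMPU, −78 °C) and alkylation with bromide 16 give the C5′-benzenesulfonyl derivative of 18, {[(2R)-2-[(3E,8S,9R)-5-(benzenesulfonyl)-4,8,12-trimethyl-9-[(triethylsilyl)oxy]trideca-3,11-dien-1-yl]-2,8-dimethyl-3,4-dihydro-2H-chromen-6-yl]oxy}tri(propan-2-yl)silane F7 (both epimers at C5′). Reductive desulfonylation (PdCl2(dppp) cat., LiBHEt3, THF, 0 °C) returns to the route at 18.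

Step 5. The oxidation may run on to the aldehyde stage, may stop at partial conversion, or may attack the benzylic C4 position. The fallback builds the (E)-allylic alcohol by cleavage and olefination. It sets out from 7, whose trisubstituted alkene is cleaved (OsO4 cat., NaIO4, 2,6-lutidine, dioxane/H2O, rt) to 3-[(2S)-2,8-dimethyl-6-{[tri(propan-2-yl)silyl]oxy}-3,4-dihydro-2H-chromen-2-yl]propanal F4 (the descriptor changes by priority only). An E-selective Wittig reaction with the stabilised ylide ethyl 2-(triphenylphosphoranylidene)propanoate (toluene, 60 °C) gives ethyl (2E)-5-[(2R)-2,8-dimethyl-6-{[tri(propan-2-yl)silyl]oxy}-3,4-dihydro-2H-chromen-2-yl]-2-methylpent-2-enoate F5. Reduction with i-Bu2AlH (CH2Cl2, −78 °C) returns to the route at 8.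

Further compounds
F1 | step 4 | 3-bromo-4-chloro-5-methylphenol | Cc1cc(O)cc(Br)c1Cl
F2 | step 4 | (3-bromo-4-chloro-5-methylphenoxy)tri(propan-2-yl)silane | Cc1cc(O[Si](C(C)C)(C(C)C)C(C)C)cc(Br)c1Cl
F3 | step 4 | (3R)-1-[2-chloro-3-methyl-5-{[tri(propan-2-yl)silyl]oxy}phenyl]-3,7-dimethyloct-6-en-3-ol | Cc1cc(O[Si](C(C)C)(C(C)C)C(C)C)cc(CC[C@](C)(O)CCC=C(C)C)c1Cl
F4 | step 5 | 3-[(2S)-2,8-dimethyl-6-{[tri(propan-2-yl)silyl]oxy}-3,4-dihydro-2H-chromen-2-yl]propanal | O=CCC[C@]1(C)CCc2cc(O[Si](C(C)C)(C(C)C)C(C)C)cc(C)c2O1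
F5 | step 5 | ethyl (2E)-5-[(2R)-2,8-dimethyl-6-{[tri(propan-2-yl)silyl]oxy}-3,4-dihydro-2H-chromen-2-yl]-2-methylpent-2-enoate | CCOC(=O)/C(C)=C/CC[C@]1(C)CCc2cc(O[Si](C(C)C)(C(C)C)C(C)C)cc(C)c2O1
F6 | step 11 | {[(2R)-2-[(3E)-5-(benzenesulfonyl)-4-methylpent-3-en-1-yl]-2,8-dimethyl-3,4-dihydro-2H-chromen-6-yl]oxy}tri(propan-2-yl)silane | O=S(=O)(C/C(C)=C/CC[C@]1(C)CCc2cc(O[Si](C(C)C)(C(C)C)C(C)C)cc(C)c2O1)c1ccccc1
F7 | step 11 | {[(2R)-2-[(3E,8S,9R)-5-(benzenesulfonyl)-4,8,12-trimethyl-9-[(triethylsilyl)oxy]trideca-3,11-dien-1-yl]-2,8-dimethyl-3,4-dihydro-2H-chromen-6-yl]oxy}tri(propan-2-yl)silane (both epimers at C5′) | CC(C)=CC[C@@H](O[Si](CC)(CC)CC)[C@@H](C)CCC(/C(C)=C/CC[C@]1(C)CCc2cc(O[Si](C(C)C)(C(C)C)C(C)C)cc(C)c2O1)S(=O)(=O)c1ccccc1
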